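59.5% of the pool of substrate and open intermediate stands as open intermediate in the alder and elm runs, summed over their readings from 1.50 min on. We carry this open share, c(open intermediate) / (c(open intermediate) + c(substrate)), as a reading that bears the scatter of the tables.

| setting | alder | elm | oak | flask |
|---|---|---|---|---|
| substrate | 0.011 M (fed, over 20 s) | 0.017 M (fed, over 20 s) | 0.023 M (fed, over 20 s) | 0.023 M (fed, over 20 s) |
| partner | 1.5 equiv | 1.5 equiv | 3 equiv | 1.50 equiv |
| remark | run made earlier; the fed solution adds 0.20 times the starting volume | run made earlier; the fed solution adds 0.20 times the starting volume | run made earlier; the fed solution adds 0.20 times the starting volume | the fed solution adds 0.20 times the starting volume |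
| time |  |  |  | 3.0 min |

| run | time / min | open intermediate / % | substrate / % | target / % | side product / % |
|---|---|---|---|---|---|
| alder | 0.500 | 33.5 | 25.8 | 41.3 | 0 |
| alder | 1.00 | 20.5 | 14.3 | 62.7 | 0 |
| alder | 1.50 | 17.0 | 12.6 | 72.1 | 0.1 |
| alder | 2.00 | 15.8 | 9.8 | 73.1 | 0 |
| alder | 2.50 | 13.7 | 10.7 | 75.6 | 0.3 |
| alder | 3.00 | 12.9 | 9.4 | 76.8 | 0.1 |
| alder | 4.00 | 13.1 | 10.8 | 77.4 | 1.4 |
| elm | 0.500 | 29.4 | 25.4 | 46.6 | 0.3 |
| elm | 1.00 | 20.3 | 14.1 | 65.7 | 1.6 |
| elm | 1.50 | 16.7 | 9.5 | 75.0 | 1.5 |
| elm | 2.00 | 13.4 | 6.7 | 78.4 | 0.4 |
| elm | 2.50 | 12.9 | 9.2 | 78.4 | 1.0 |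
| elm | 3.00 | 10.8 | 7.5 | 79.5 | 0 |
| elm | 4.00 | 12.2 | 7.9 | 80.2 | 0 |
| oak | 0.333 | 23.7 | 36.0 | 38.5 | 2.0 |
| oak | 0.833 | 10.4 | 7.4 | 81.3 | 1.7 |
| oak | 1.50 | 2.9 | 5.4 | 93.9 | 0.9 |
| oak | 2.50 | 1.2 | 3.7 | 97.0 | 0.4 |
| oak | 4.00 | 2.4 | 2.8 | 97.1 | 0 |

(scatter of a reading: 1 percentage point)

- the largest share of what was charged as substrate, at 3.0 min belongs to (target / open intermediate / side product / substrate)
- the largest share itself, whichever of these holds it, in percent of the substrate charged

- every charge counts on the volume at the start, and the solution that is fed holds the whole dose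
- the numbers in the tables scatter with a standard deviation of 1 percentage point

The runs put their events in order of time. The feed ends at 20 s, and at 0.500 min the alder run shows an open share of 56.5%, while its target, at 41.3%, has yet to climb to 76.8% at 3.00 min. We do not take the exchange between substrate and open intermediate as a steady split during this climb, but from the stall on, where we reckon with the pool at the later open share, which reads higher than that early one. Next comes the stall: the elm target moves from 78.4% at 2.00 min to 80.2% at 4.00 min, with 20.1% still in the pool. The oak run, with twice the equivalents of partner, has a pool of 4.90% at 2.50 min. Side product reads 1.4% in the alder run at 4.00 min, against a scatter of 1 point.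

The forecast gives target at 81.5%, holding that “the partner is what limits the yield”. Our own step is the split: the 18.5% that this leaves divides, by the open share, into 11.0% open intermediate and 7.49% substrate.

    substrate ⇌ open intermediate (K = 1.60, k = 0.200 s⁻¹)
    partner → second intermediate (k = 0.0530 s⁻¹)
    open intermediate + second intermediate → target (k = 17.0 L mol⁻¹ s⁻¹)
    2 second intermediate → homo product (k = 7.80 L mol⁻¹ s⁻¹)
    substrate + second intermediate → side product (k = 0.0600 L mol⁻¹ s⁻¹)

The flask gives target at 81.2%, with 11.4% open intermediate and 7.12% substrate, an open share of 61.6%. Partner, the limiting reagent, is down to 0.0072% of its charge, and target stands at 81.4% at 30.0 min. The neighbouring flask with 0.380 equiv of partner ends with 31.7% target, so its pool is 68.3%, which the open share splits into 40.6% open intermediate and 27.7% substrate. That flask holds 26.2% substrate and, as its largest share, 42.0% open intermediate.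

(All runs are simulated with made-up constants; the scatter is artificial.)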